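Our unit is the e-fold: the natural logarithm of the two substrates charged over the fraction of them left.

| flask | left-handed substrate | right-handed substrate | partner | free catalyst | racemization catalyst | impurity | remark | time |
|---|---|---|---|---|---|---|---|---|
| elm | 1 mM | 1 mM | 2.2 mM | 0.15 mM | 1 µM | 8 µM | run made earlier |  |
| oak | 1 mM | 1 mM | 2.2 mM | 0.15 mM | 1 µM | 32 µM | run made earlier |  |
| flask | 1.0 mM | 1.0 mM | 2.20 mM | 0.15 mM | 1.0 µM | 16 µM |  | 4.0 min |

| run | time / min | left-handed substrate / % | right-handed substrate / % |
|---|---|---|---|
| elm | 0.333 | 41.7 | 50.1 |
| elm | 0.500 | 42.5 | 49.5 |
| elm | 0.833 | 39.3 | 47.5 |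
| elm | 1.33 | 38.1 | 45.9 |
| elm | 2.50 | 38.9 | 43.3 |
| elm | 4.00 | 39.0 | 39.5 |
| oak | 0.333 | 43.2 | 49.4 |
| oak | 0.500 | 43.1 | 49.3 |
| oak | 0.833 | 40.6 | 47.8 |
| oak | 1.33 | 41.3 | 45.6 |
| oak | 2.50 | 40.6 | 45.3 |
| oak | 4.00 | 40.2 | 40.2 |

(readings scatter by 1 percentage point)

- free catalyst is single-handed; left-handed substrate and right-handed substrate are mirror images of each other, charged as a racemate, each of them at the stated concentration
- what may be going on: partner + free catalyst + left-handed substrate -> free catalyst + left-handed product; partner + free catalyst + right-handed substrate -> free catalyst + right-handed product; left-handed substrate + racemization catalyst <-> right-handed substrate + racemization catalyst; 2 free catalyst -> spent catalyst A; free catalyst + impurity -> spent catalyst B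
- an excess is the difference of the two amounts in percent of their sum
- an excess is below zero if the other one leads

1. part of the left-handed substrate and right-handed substrate charged together that has reacted at 4.0 min
2. excess of left-handed product over right-handed product in the product at 4.0 min
3. excess of right-handed substrate over left-handed substrate among what is left of the two at 4.0 min

At 4.00 min the elm run reads 0.242 and the oak run, with more impurity, reads 0.218. The flask, at 16 µM of impurity, lies between them, so a straight line gives 0.234. We call this E, the exposure: the e-folds of substrate that the free catalyst gets through by the asked time. Partner stands as a factor in both product steps, so E should grow with the partner charge while the catalyst's life holds.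

We commit to c = 20.9%. One number is not enough, because E counts loss and not hand. At 0.333 min elm shows left-handed substrate at 41.7% and right-handed at 50.1%, but at 4.00 min it shows 39.0% and 39.5%. So we expect eS near zero and eP high, and nothing sharper.

The forecast gives c 20%, below ours, with eP 88% and eS 2.5%, “Assuming a selectivity of about 20”.

The flask gives c 20.5%, which is E = 0.229, with eS 2.01% and eP 97.2%. The forecast parts from it on eP, by 9.2 percentage points; the selectivity factor, the ratio of the two product rate constants, is 79.0.

    partner + free catalyst + left-handed substrate → free catalyst + left-handed product (k = 49000 L² mol⁻² s⁻¹)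
    partner + free catalyst + right-handed substrate → free catalyst + right-handed product (k = 620 L² mol⁻² s⁻¹)
    left-handed substrate + racemization catalyst ⇌ right-handed substrate + racemization catalyst, rate k3*[racemization catalyst]*[left-handed substrate] forward; the back reaction follows from the equilibrium constant (k = 9800 L mol⁻¹ s⁻¹)
    2 free catalyst → spent catalyst A (k = 310 L mol⁻¹ s⁻¹)
    free catalyst + impurity → spent catalyst B (k = 16000 L mol⁻¹ s⁻¹)

By the left-handed step, partner's half-life is 1.6 min with the charges held, 8.2 min at 0.575 min and 47 min at 4.00 min, longer than the run. Free catalyst then stands at 4.26% of its charge, with spent catalyst A at 85.1%, more than spent catalyst B at 10.7%.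

For a neighbour flask charged with 8.8 mM of partner, we scale E with the partner charge and estimate 0.936, so c near 60.8%. Computed, that neighbour gives c 55.3%, below the estimate, which is E = 0.805.

The numbers in the tables were computed from invented constants, noise included.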